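The 19-membered ring is opened at the C(sp2)–C(sp3) bond between ring D (the meta-disubstituted ring) and the CH2CH2 bridge leading to ring A; the key step exploits that this bridge is saturated, so its two carbons can arrive as a ring A vinyl group. Rings A and C are the same 1-alkyl-3-aryloxy-4,5-dioxygenated unit, so both halves come from one aldehyde by Chan–Lam arylation and methylenation. A bromide/chloride pair allows two hydroboration/B-alkyl Suzuki couplings in sequence: the first joins the halves (ring B–CH2CH2–ring C); the second, on a linear tetra-aryl chloro styrene, forms the last bridge and closes the macrocycle in one pot at the saturated oxidation level. BBr3 then frees the four phenols.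

Key step: step 6

Remark (assumption): the target has no stereocentre, and the 19-membered cyclophane is taken as conformationally mobile, so there is no enantiomer to control; the achiral compound itself is the target.

Remark (ring labels): A and C are the two 4,5-dihydroxylated rings. A is bonded through oxygen to the para-phenylene ring B, and C through oxygen to the meta-phenylene ring D. The bridges are B–CH2CH2–C and D–CH2CH2–A.

Step 1
Reactants: 1 3-hydroxy-4,5-dimethoxybenzaldehyde; 2 4-bromophenylboronic acid
Product: 3 3-(4-bromophenoxy)-4,5-dimethoxybenzaldehyde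
Conditions: Cu(OAc)2 (20 mol %), pyridine, 4 Å MS, CH2Cl2, O2 (1 atm), rt
Reagents that add atoms: none
Why: Chan–Lam oxidative O-arylation, in which the copper phenoxide is transmetalated by the arylboronic acid and C–O reductive elimination forms the diaryl ether at room temperature, should leave the C–Br bond and the aldehyde untouched and tolerate the single ortho-methoxy group.

Step 2
Reactants: 3 3-(4-bromophenoxy)-4,5-dimethoxybenzaldehyde
Product: 4 1-(4-bromophenoxy)-5-ethenyl-2,3-dimethoxybenzene
Conditions: Ph3PCH3Br, KOtBu, THF, 0 °C → rt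
Reagents that add atoms: methyltriphenylphosphonium bromide, C[P+](c1ccccc1)(c1ccccc1)c1ccccc1.[Br-] (delivers CH2 through the ylide C=P(c1ccccc1)(c1ccccc1)c1ccccc1 formed with KOtBu)
Why: Wittig methylenation of a non-enolisable aromatic aldehyde should give the styrene, the aryl bromide and the ether groups being inert to the ylide.

Step 3
Reactants: 1 3-hydroxy-4,5-dimethoxybenzaldehyde; 5 3-chlorophenylboronic acid
Product: 6 3-(3-chlorophenoxy)-4,5-dimethoxybenzaldehyde
Conditions: Cu(OAc)2 (20 mol %), pyridine, 4 Å MS, CH2Cl2, O2 (1 atm), rt
Reagents that add atoms: none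
Why: the same Chan–Lam O-arylation as in step 1 should give the second diaryl ether, the C–Cl bond being inert to copper at room temperature.

Step 4
Reactants: 6 3-(3-chlorophenoxy)-4,5-dimethoxybenzaldehyde
Product: 7 1-(3-chlorophenoxy)-5-ethenyl-2,3-dimethoxybenzene
Conditions: Ph3PCH3Br, KOtBu, THF, 0 °C → rt
Reagents that add atoms: methyltriphenylphosphonium bromide, C[P+](c1ccccc1)(c1ccccc1)c1ccccc1.[Br-] (delivers CH2 through the ylide C=P(c1ccccc1)(c1ccccc1)c1ccccc1 formed with KOtBu)
Why: Wittig methylenation as in step 2 should give the ring C styrene with the aryl chloride intact.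

Step 5
Reactants: 7 1-(3-chlorophenoxy)-5-ethenyl-2,3-dimethoxybenzene; 4 1-(4-bromophenoxy)-5-ethenyl-2,3-dimethoxybenzene
Product: 9 1-(3-chlorophenoxy)-5-{2-[4-(5-ethenyl-2,3-dimethoxyphenoxy)phenyl]ethyl}-2,3-dimethoxybenzene, via ring C alkyl-9-BBN borane 8 (not isolated)
Conditions: 7 (slight excess), 9-BBN, THF, 0 °C → rt; then aq K3PO4, 4, Pd(dppf)Cl2 (5 mol %), THF/DMF, 50 °C
Reagents that add atoms: 9-BBN (9-borabicyclo[3.3.1]nonane), B1C2CCCC1CCC2 (its boron bicycle is held in 8 only; 9 keeps one hydrogen from it)
Why: 9-BBN should hydroborate the styrene anti-Markovnikov to the primary alkylborane 8, and the B-alkyl Suzuki–Miyaura coupling with Pd(dppf) should insert only into the C–Br bond of 4, so the aryl chloride is kept, while the vinyl group of 4 meets no free B–H (7 in excess, base added first) and Heck arylation is slow at 50 °C.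

Step 6
Reactants: 9 1-(3-chlorophenoxy)-5-{2-[4-(5-ethenyl-2,3-dimethoxyphenoxy)phenyl]ethyl}-2,3-dimethoxybenzene
Product: 11 tetra-O-methyl ether of the target macrocycle, via ring A alkyl-9-BBN borane 10 (not isolated)
Conditions: 9-BBN, THF, rt; then slow addition (syringe pump) to Pd(OAc)2/SPhos, K3PO4, THF/H2O, 65 °C, final ca. 2 mM
Reagents that add atoms: 9-BBN (9-borabicyclo[3.3.1]nonane), B1C2CCCC1CCC2 (its boron bicycle is held in 10 only; 11 keeps one hydrogen from it)
Why: 9-BBN adds syn and anti-Markovnikov across the ring A vinyl group so that boron sits on the terminal carbon; base then converts the B-alkyl-9-BBN into its borate, Pd(0)/SPhos inserts into the ring D C–Cl bond, the primary alkyl group passes from boron to palladium within the same molecule, and reductive elimination forms the ring D C(sp2)–CH2 bond. The closest known reaction type is the B-alkyl Suzuki–Miyaura macrocyclisation of an ω-haloaryl alkylborane, run as a one-pot hydroboration/cross-coupling. The one ring closed is the 19-membered macrocycle, formed by intramolecular cross-coupling at the aryl–CH2 bond under pseudo-high dilution (slow addition of 10 to the catalyst), which should favour ring closure over oligomerisation. No stereocentre is formed, so no stereocontrol element is needed. The step needs regioselective hydroboration, secured by the bulk of 9-BBN on a monosubstituted styrene, and a single site of oxidative addition, secured because the chloride is the only carbon–halogen bond left and the methyl and diaryl ethers are inert. Because the bridge is made saturated, no stilbene geometry constrains the ring, and the two diaryl ether hinges and the existing ethano bridge should let the chain ends meet without strain.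

Step 7
Reactants: 11 tetra-O-methyl ether of the target macrocycle
Product: 12 target macrocyclic bis(bibenzyl) CNP0511668.0
Conditions: BBr3 (excess), CH2Cl2, −78 °C → rt; then MeOH/H2O, 0 °C
Reagents that add atoms: none
Why: BBr3 demethylation, in which boron coordinates each methoxy oxygen and bromide attacks the methyl carbon (SN2), should cleave the four aryl methyl ethers but not the diaryl ethers, and aqueous work-up hydrolyses the aryl borates to the two catechols.

Compound list
1 | 3-hydroxy-4,5-dimethoxybenzaldehyde | COc1cc(C=O)cc(O)c1OC | starting material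
2 | 4-bromophenylboronic acid | OB(O)c1ccc(Br)cc1 | starting material
3 | 3-(4-bromophenoxy)-4,5-dimethoxybenzaldehyde | COc1cc(C=O)cc(Oc2ccc(Br)cc2)c1OC | intermediate
4 | 1-(4-bromophenoxy)-5-ethenyl-2,3-dimethoxybenzene | COc1cc(C=C)cc(Oc2ccc(Br)cc2)c1OC | intermediate
5 | 3-chlorophenylboronic acid | OB(O)c1cccc(Cl)c1 | starting material
6 | 3-(3-chlorophenoxy)-4,5-dimethoxybenzaldehyde | COc1cc(C=O)cc(Oc2cccc(Cl)c2)c1OC | intermediate
7 | 1-(3-chlorophenoxy)-5-ethenyl-2,3-dimethoxybenzene | COc1cc(C=C)cc(Oc2cccc(Cl)c2)c1OC | intermediate
8 | 9-{2-[3-(3-chlorophenoxy)-4,5-dimethoxyphenyl]ethyl}-9-borabicyclo[3.3.1]nonane (not isolated) | COc1cc(CCB2C3CCCC2CCC3)cc(Oc2cccc(Cl)c2)c1OC | intermediate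
9 | 1-(3-chlorophenoxy)-5-{2-[4-(5-ethenyl-2,3-dimethoxyphenoxy)phenyl]ethyl}-2,3-dimethoxybenzene | COc1cc(C=C)cc(Oc2ccc(CCc3cc(OC)c(OC)c(Oc4cccc(Cl)c4)c3)cc2)c1OC | intermediate
10 | 9-{2-[3-(4-{2-[3-(3-chlorophenoxy)-4,5-dimethoxyphenyl]ethyl}phenoxy)-4,5-dimethoxyphenyl]ethyl}-9-borabicyclo[3.3.1]nonane (not isolated) | COc1cc(CCB2C3CCCC2CCC3)cc(Oc2ccc(CCc3cc(OC)c(OC)c(Oc4cccc(Cl)c4)c3)cc2)c1OC | intermediate
11 | tetra-O-methyl ether of the target: 19-membered bis(bibenzyl) diether with four OMe groups on rings A and C | COc1cc2cc(c1OC)Oc1ccc(cc1)CCc1cc(OC)c(OC)c(c1)Oc1cccc(c1)CC2 | intermediate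
12 | target CNP0511668.0: 19-membered bis(bibenzyl) with A–O–B(para), B–CH2CH2–C, C–O–D(meta), D–CH2CH2–A and a 4,5-diol on each of rings A and C (achiral) | Oc1cc2cc(c1O)Oc1ccc(cc1)CCc1cc(O)c(O)c(c1)Oc1cccc(c1)CC2 | target

Total step count: 7. Longest linear sequence: 5 steps (steps 1, 2, 5, 6, 7 or steps 3, 4, 5, 6, 7).

Steps most likely to fail

Step 6. Ring closure may lose to intermolecular coupling (oligomerisation), or oxidative addition into the C–Cl bond may be slow enough at high dilution for the alkylborane to decay by protodeboronation or β-hydride loss. The fallback closes the same ring by olefin metathesis in place of cross-coupling and sets out from 9. Suzuki–Miyaura vinylation of the aryl chloride with potassium vinyltrifluoroborate (Pd(OAc)2/RuPhos, K2CO3, toluene/H2O, 85 °C, normal concentration) should give the bis-styrene 1-(3-ethenylphenoxy)-5-{2-[4-(5-ethenyl-2,3-dimethoxyphenoxy)phenyl]ethyl}-2,3-dimethoxybenzene F1. Ring-closing metathesis of F1 (second-generation Ru–NHC benzylidene catalyst, toluene, 80 °C, high dilution) should then close the 19-membered ring as the macrocyclic stilbene F2 with loss of ethene. Hydrogenation of F2 (H2, Pd/C, EtOAc), whichever alkene geometry forms, comes back to the route at 11.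

Step 5. Chemoselectivity may be lost through hydroboration of the vinyl group of 4 by residual B–H or through Heck-type arylation of that vinyl group, and borane 8 may protodeboronate. The fallback builds the bridge by Heck coupling and hydrogenation and introduces the ring A vinyl group afterwards; it sets out from 3 and 7. Heck coupling of 7 with 3 (Pd(OAc)2, P(o-tol)3, NaOAc, DMF, 100 °C; C–Cl inert) should give the (E)-stilbene aldehyde F3. Hydrogenation of the alkene over Pd/C poisoned with diphenyl sulfide (H2 1 atm, EtOAc, rt), conditions chosen to spare the aryl chloride and the aromatic aldehyde, should give the bibenzyl aldehyde F4. Wittig methylenation of F4 (Ph3PCH3Br, KOtBu, THF) comes back to the route at 9.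

Step 3. Transmetalation of the electron-poor boronic acid may be slow, and the boronic acid may be consumed by oxidation to the phenol and by homocoupling before the hindered phenol is arylated (the same concern holds, to a lesser degree, for step 1). The fallback replaces oxidative coupling of a boronic acid by an Ullmann-type coupling of an aryl iodide and sets out from 1. Heating 1 with 1-chloro-3-iodobenzene (CuI, picolinic acid, K3PO4, DMSO, 90 °C) should engage the C–I bond only and give 6 itself, where the route is rejoined; no new compound is made (F0).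

Further compounds
F1 | step 6 | 1-(3-ethenylphenoxy)-5-{2-[4-(5-ethenyl-2,3-dimethoxyphenoxy)phenyl]ethyl}-2,3-dimethoxybenzene | COc1cc(C=C)cc(Oc2ccc(CCc3cc(OC)c(OC)c(Oc4cccc(C=C)c4)c3)cc2)c1OC
F2 | step 6 | macrocyclic (E)-stilbene: 11 with CH=CH in place of the CH2CH2 bridge between rings D and A | COc1cc2cc(c1OC)Oc1ccc(cc1)CCc1cc(OC)c(OC)c(c1)Oc1cccc(c1)/C=C/2
F3 | step 5 | 3-(4-{(E)-2-[3-(3-chlorophenoxy)-4,5-dimethoxyphenyl]ethenyl}phenoxy)-4,5-dimethoxybenzaldehyde | COc1cc(C=O)cc(Oc2ccc(/C=C/c3cc(OC)c(OC)c(Oc4cccc(Cl)c4)c3)cc2)c1OC
F4 | step 5 | 3-(4-{2-[3-(3-chlorophenoxy)-4,5-dimethoxyphenyl]ethyl}phenoxy)-4,5-dimethoxybenzaldehyde | COc1cc(C=O)cc(Oc2ccc(CCc3cc(OC)c(OC)c(Oc4cccc(Cl)c4)c3)cc2)c1OC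
F0 | step 3 | none | none
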